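A direct plan would start from the finished arene: Friedel–Crafts acylation of 1,3,5-trimethoxy-2,4-dimethylbenzene A1 with hexadecanoyl chloride to ketone A2, cleavage of one ortho ether to phenol A3, oxidative closure of the pyranone onto the fatty chain to chromone A4, then double demethylation. Its weakest steps would be:
- the oxidative ring closure, which would need two dehydrogenations of an unactivated CH2–CH2 and O1–C2 bond formation on an electron-rich hexasubstituted arene, without close precedent;
- the two ether cleavages, which would add length without complexity and expose the chromone to BBr3;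
- the acylation between two methoxy groups, where AlCl3 could cleave the ethers.

The benzene ring is made last. The route exploits that C7 of the benzo ring is a carbonic-acid-level carbon flanked by the two methyl-bearing carbons C6 and C8. A monocyclic 4-pyranone carrying an ethyl group on C8a and a propanoyl group on C4a (chromone numbering) is assembled from an acylketene and symmetric heptane-3,5-dione; the carbocycle C4a–C5–C6–C7–C8–C8a is then closed by a [5+1] Claisen–Dieckmann annulation in which dimethyl carbonate supplies C7. C7–C8 and C6–C7 form, both phenols and both methyl groups appear in place and the ring aromatises in one operation. No phenol is protected, no arene is acylated and the fatty chain is never oxidised, so the weak steps above have no counterpart.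

Key step: step 3

Assumption: atom labels C2 to C8a follow the chromone numbering of the target throughout; the target is achiral, so no stereocentre has to be set.

Step 1
Reactants: 1 tetradecanoyl chloride (myristoyl chloride); 2 Meldrum's acid (2,2-dimethyl-1,3-dioxane-4,6-dione)
Product: 3 5-(1-hydroxytetradecylidene)-2,2-dimethyl-1,3-dioxane-4,6-dione
Conditions: 2 (1.0 equiv), pyridine (2.2 equiv), CH2Cl2, 0 °C; 1 (1.05 equiv), 0 °C to rt, 3 h; 1 M HCl wash; used crude
Reagents that add atoms: Meldrum's acid 2, CC1(C)OC(=O)CC(=O)O1
Why: C-acylation of the highly acidic methylene of Meldrum's acid by the acid chloride with pyridine as base, the product being held as the hydrogen-bonded enol; no stereocentre is formed.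

Step 2
Reactants: 3 5-(1-hydroxytetradecylidene)-2,2-dimethyl-1,3-dioxane-4,6-dione; 4 heptane-3,5-dione
Product: 7 2-ethyl-3-propanoyl-6-tridecyl-4H-pyran-4-one, via tetradecanoylketene 5 (not isolated), via triacylmethane 6 (not isolated)
Conditions: 4 (2.0 equiv), toluene, 110 °C, slow addition of 3 over 2 h; then TsOH·H2O (10 mol %), Dean–Stark, 110 °C, 2 h
Reagents that add atoms: heptane-3,5-dione 4, CCC(=O)CC(=O)CC
Why: Acylketene route to 4-pyranones: retro-[4+2] loss of acetone and CO2 from 3 gives tetradecanoylketene 5, whose ketene carbon is attacked by the central carbon of the hydrogen-bonded enol of 4 (O-acylation of the enol is reversible through the same ketene) to give triacylmethane 6, and acid-catalysed cyclodehydration of its 1,3,5-triketone unit can give only 7 because the two propanoyl groups are equivalent; no stereocentre is formed.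

Step 3
Reactants: 7 2-ethyl-3-propanoyl-6-tridecyl-4H-pyran-4-one; 8 dimethyl carbonate
Product: 10 5,7-dihydroxy-6,8-dimethyl-2-tridecyl-4H-chromen-4-one, via keto ester 9 (not isolated)
Conditions: NaH (4.0 equiv), (MeO)2CO (2.5 equiv), MeOH (0.1 equiv), THF, 65 °C, 16 h; then 1 M HCl, 0 °C
Reagents that add atoms: dimethyl carbonate 8, COC(=O)OC
Why: Tandem Claisen–Dieckmann condensation ([5+1] benzannulation): NaH (and the NaOMe it generates) removes the most acidic proton of 7, on the CH2 of the ring-ethyl group, which is vinylogous to both the pyranone carbonyl and the propanoyl carbonyl, and the exocyclic carbon of this dienolate is acylated by dimethyl carbonate to give the enolate of ester 9. The enolate of the propanoyl CH2 (C6) then attacks the ester carbon (C7) in a Dieckmann condensation, a 6-(enolexo)-exo-trig closure of the carbocycle C4a–C5–C6–C7–C8–C8a; loss of methoxide and two enolisations give the bis-phenoxide of 10, and this aromatisation is the irreversible step that should draw the preceding equilibria forward. The closest known reaction types are the carbomethoxylation of ketones with NaH and dimethyl carbonate, the base-induced cyclisation of 5-oxo esters to cyclohexane-1,3-diones and that of 2-acylarylacetic esters to naphthalene-1,3-diols, with the 4-pyranone of 7 in the place of the arene. No stereocentre remains, because the stereocentre of 9 and those of the cyclised trione are erased by enolisation. The step needs carbon acylation at the ethyl CH2 and not at the α-CH2 of the tridecyl chain, and C- rather than O-cyclisation: the first is secured by the double vinylogous activation of the ethyl group (the tridecyl CH2 feels only the pyranone carbonyl, and acylation at the propanoyl CH2 instead would lead to the same ring), the second because the enol lactone from O-attack and any enol carbonates are reopened by methoxide whereas only the carbocycle can aromatise. As its anion, 7 is also shielded from attack of methoxide on the pyranone ring.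

## Compound list
1 | tetradecanoyl chloride (myristoyl chloride) | CCCCCCCCCCCCCC(=O)Cl | starting material
2 | Meldrum's acid (2,2-dimethyl-1,3-dioxane-4,6-dione) | CC1(C)OC(=O)CC(=O)O1 | starting material
3 | 5-(1-hydroxytetradecylidene)-2,2-dimethyl-1,3-dioxane-4,6-dione | CCCCCCCCCCCCCC(O)=C1C(=O)OC(C)(C)OC1=O | intermediate
4 | heptane-3,5-dione | CCC(=O)CC(=O)CC | starting material
5 | tetradecanoylketene (3-oxohexadec-1-en-1-one), formed in the flask | CCCCCCCCCCCCCC(=O)C=C=O | intermediate
6 | 4-propanoylicosane-3,5,7-trione (triacylmethane), formed in the flask | CCCCCCCCCCCCCC(=O)CC(=O)C(C(=O)CC)C(=O)CC | intermediate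
7 | 2-ethyl-3-propanoyl-6-tridecyl-4H-pyran-4-one | CCCCCCCCCCCCCc1cc(=O)c(C(=O)CC)c(CC)o1 | intermediate
8 | dimethyl carbonate | COC(=O)OC | starting material
9 | methyl 2-(4-oxo-3-propanoyl-6-tridecyl-4H-pyran-2-yl)propanoate (racemic, present as its sodium enolate), formed in the flask | CCCCCCCCCCCCCc1cc(=O)c(C(=O)CC)c(C(C)C(=O)OC)o1 | intermediate
10 | 5,7-dihydroxy-6,8-dimethyl-2-tridecyl-4H-chromen-4-one (achiral) | CCCCCCCCCCCCCc1cc(=O)c2c(O)c(C)c(O)c(C)c2o1 | target

Total step count: 3. Longest linear sequence: 3 steps (1 to 3 to 7 to 10).

Steps most likely to fail

Step 3. The Dieckmann closure may stall because the ester of 9 sits inside a stabilised carbanion, or the first acylation may fall on the α-CH2 of the tridecyl chain. The fallback inverts the roles so that the ester sits on the ring carbon C4a and the ketone on the side chain. It sets out from 3. Thermolysis of 3 in the presence of methyl (E)-3-(pyrrolidin-1-yl)pent-2-enoate F1 (from methyl 3-oxopentanoate and pyrrolidine), followed by TsOH, would give methyl 2-ethyl-4-oxo-6-tridecyl-4H-pyran-3-carboxylate F2 by the enamine route to 4-pyranones. Deprotonation of the ring-ethyl CH2 with lithium diisopropylamide (2.2 equiv) and acylation with N-methoxy-N-methylpropanamide would give methyl 4-oxo-2-(3-oxopentan-2-yl)-6-tridecyl-4H-pyran-3-carboxylate F3. NaOMe in MeOH would then close C5–C6 by Dieckmann condensation of the ethyl ketone onto the ring ester, which is not part of the carbanion, and the route is rejoined at 10.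

Step 2. The ketene may be consumed by dimerisation or by O-acylation of the enol faster than by C-acylation, and aldol aromatisation of 6 may compete with pyranone formation. The fallback sets out from 4, which would be condensed with pyrrolidine to (E)-5-(pyrrolidin-1-yl)hept-4-en-3-one F4, a purely carbon-nucleophilic partner. Ketene 5 released from 3 would add across its enamine double bond (inverse-demand hetero-Diels–Alder reaction) and acid would expel pyrrolidine, so that the route is rejoined at 7 without passing through 6.

Step 1. Over-acylation of Meldrum's acid may occur, or 3 may lose acetone and CO2 during isolation and the ketene may then dimerise. The fallback sets out from 1: Claisen condensation with the lithium enolate of tert-butyl acetate (2 equiv, THF, −78 °C) would give tert-butyl 3-oxohexadecanoate F5, a storable ketene precursor. Heated with 4 in xylene at 140 °C it would lose tert-butanol, and the route is rejoined at ketene 5.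

Further compounds
F1 | step 3 | methyl (E)-3-(pyrrolidin-1-yl)pent-2-enoate | CC/C(N1CCCC1)=C\C(=O)OC
F2 | step 3 | methyl 2-ethyl-4-oxo-6-tridecyl-4H-pyran-3-carboxylate | CCCCCCCCCCCCCc1cc(=O)c(C(=O)OC)c(CC)o1
F3 | step 3 | methyl 4-oxo-2-(3-oxopentan-2-yl)-6-tridecyl-4H-pyran-3-carboxylate (racemic) | CCCCCCCCCCCCCc1cc(=O)c(C(=O)OC)c(C(C)C(=O)CC)o1
F4 | step 2 | (E)-5-(pyrrolidin-1-yl)hept-4-en-3-one | CCC(=O)/C=C(\CC)N1CCCC1
F5 | step 1 | tert-butyl 3-oxohexadecanoate | CCCCCCCCCCCCCC(=O)CC(=O)OC(C)(C)C
A1 | direct plan | 1,3,5-trimethoxy-2,4-dimethylbenzene | Cc1c(OC)cc(OC)c(C)c1OC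
A2 | direct plan | 1-(2,4,6-trimethoxy-3,5-dimethylphenyl)hexadecan-1-one | CCCCCCCCCCCCCCCC(=O)c1c(OC)c(C)c(OC)c(C)c1OC
A3 | direct plan | 1-(2-hydroxy-4,6-dimethoxy-3,5-dimethylphenyl)hexadecan-1-one | CCCCCCCCCCCCCCCC(=O)c1c(O)c(C)c(OC)c(C)c1OC
A4 | direct plan | 5,7-dimethoxy-6,8-dimethyl-2-tridecyl-4H-chromen-4-one | CCCCCCCCCCCCCc1cc(=O)c2c(OC)c(C)c(OC)c(C)c2o1
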